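Slowness is where I start: in the dawn flask the uncatalysed step alone gives substrate a half-life of 25 d, longer than the 5.0 d run, so I count that step as the source of a seed of target.

    substrate + coupling partner + target → 2 target (k1 = 7580 /M²/h)
    substrate + coupling partner → target (k2 = 0.112 /M/h)
    2 coupling partner → self-condensation product (k3 = 5.74 /M/h)
    coupling partner ⇌ dormant form (K4 = 2.0, k4 = 0.0178 /h)

| flask | substrate | coupling partner | time | remark |
|---|---|---|---|---|
| spring | 10 mM (fed, over 4.00 d) | 1.05 equiv | 5.0 d | a stirred flask in which substrate is dosed at a steady rate over 4.00 d without added volume, worked up at 5.0 d |
| autumn | 10 mM | 1.05 equiv (fed, over 4.00 d) | 5.0 d | a stirred flask in which coupling partner is dosed at a steady rate over 4.00 d without added volume, worked up at 5.0 d |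
| dawn | 10 mM | 1.05 equiv | 5.0 d | everything together in a closed stirred flask, run for 5.0 d |
| midnight | 10 mM | 1.05 equiv |  | one stirred flow tank at steady state, fed with the mixture as stated, mean residence time 5.0 d |

- a doubled species enters its step squared and goes two at a time
- the stated concentrations are those of everything mixed, before any reaction; amounts are the same in each set-up
- the feed brings no volume worth counting
- run time (spring): 5.0 d

1. order of the set-ups by the amount of target at the outlet or at the end, in percent of the substrate put in, highest first (spring / autumn / dawn / midnight)
2. amount of target at the outlet or at the end, in percent of the substrate put in, spring
3. amount of target at the outlet or at the end, in percent of the substrate put in, autumn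
4. amount of target at the outlet or at the end, in percent of the substrate put in, dawn
5. amount of target at the outlet or at the end, in percent of the substrate put in, midnight

I climb the ladder from the fastest rung, with everything as charged in the dawn flask, and write A, B and T for the concentrations of substrate, coupling partner and target. Once seeded, the catalysed step doubles target every 0.871 h. Self-condensation gives the coupling partner a first half-life of 8.30 h, longer than that doubling time. The exchange with the dormant form relaxes with a half-life of 1.08 d, longer again. So in the first hours the seed multiplies while self-condensation eats coupling partner, and the dormant form lags behind both.

The catalysed step and self-condensation take coupling partner equally fast when T reaches the hand-over level T* = h·B/A, where h, twice the self-condensation constant over the catalysed constant, is 1.51 mM. This is a selectivity factor: while step one dominates target growth, each e-fold of target costs T* of coupling partner in self-condensation. In dawn, T* starts at 1.59 mM, and the seed counts from 0.0148 mM, where the two target-making steps match. From seed to T* that is 4.68 e-folds, costing 7.44 mM at the charged ratio, and the rest of the charged coupling partner would make target equal to 30.6 % of the substrate. B/A falls as coupling partner goes, and I leave the dormant form out, so this is a rough estimate for dawn, not a bound, and I expect it to run low. At the start, dosing substrate has A near zero, which raises T*, and dosing coupling partner has B near zero, which lowers it. My order is therefore autumn, dawn, spring, and I leave the tank unplaced.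

The forecast, holding that “target builds only once seeded”, gives midnight > autumn > dawn > spring, with 11 % for spring, 80 % for autumn, 48 % for dawn and 84.2 % for midnight. My 30.6 % for dawn is lower than the forecast's figure.

The simulation gives midnight > autumn > dawn > spring, with 9.98 % for spring, 79.7 % for autumn, 46.9 % for dawn and 84.2 % for midnight, so the forecast stands within its margins. At 5.00 d in spring, T is 0.998 mM, above T* of 0.0369 mM. The neighbouring spring flask holds 0.260 equiv of coupling partner. At 5.00 d its T* is 0.0442 mM, and its T of 0.237 mM stands above it. Its self-condensation product is 0.611 mM, and it ends at 2.37 % target.

The rate constants are invented; no experiment stands behind them.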